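**Plan**

- Retrosynthesis: the late functions (C17 methylene, C20 aldehyde, C7/C19 acids, free hydroxyls) go back to the Δ1 cycloadduct 34. The key cut then opens C5–C10 and C3–C4 together, giving triene 33 with a 1-silyloxydiene on C9 and a Z-2-methylenoate on C6.
- Enabling feature: ring A (C1–C5, C10) is a cyclohexane with four neighbouring stereocentres (C3, C4, C5, C10), fused along C5–C10 to cyclopentane ring B (C5, C6, C8, C9, C10). C10 and C5 are therefore linked by the three-atom chain C9–C8–C6, the pattern of a type 1 intramolecular Diels–Alder adduct of a 1,3,8-nonatriene.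
- Further cuts: C4=C5 (Z-olefination), C6–C7 (auxiliary alkylation), C13–C16 (pinacol), C8–C15 and C8–C6 (two conjugate additions), C9–C10 (allylic alkylation of a meso diester).
- Forward order: ring C from cyclohexadiene, then quaternary C8, then ring D (bicyclo[3.2.1]octane), then the two side chains, then rings A and B in one step, then adjustment of C1/C2, C7, C16, C20, C19.
- Stereochemistry: C9 from the enantioselective palladium desymmetrisation; C8 by allylation anti to the C9 chain; C13 by the bridge; C6 from the oxazolidinone auxiliary; C3, C4, C5, C10 from alkene geometries, allylic strain at C6 and the exo transition state.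

Key step: step 22

Remark: atom labels C1–C20 are the gibberellane numbers of the target, β is the face of H-5 and H-9, and TBS = tert-butyldimethylsilyl, TIPS = triisopropylsilyl, PMB = 4-methoxybenzyl, Bn = benzyl.
Remark: from 6 to 32 the side-chain carbon C10 is an uncontrolled stereocentre; both epimers are carried together, the SMILES leave it undefined, and it becomes sp2 in step 21.
Remark: C7 is carried through the cycloaddition as CH2OBn, because a C7 ester would make C6–H doubly activated (α to an ester, γ to the enoate) and would require a configurationally unstable formyl ester for the olefination; the 16-ketone masks the C17 methylene during hydrogenation.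
Remark: the hand of the diphosphine in step 2 is assigned by analogy with simple cyclohexenyl acetates; if the first run shows the opposite sense, the enantiomeric ligand is used.

**Route**

Step 1
Reactants: 1 cyclohexa-1,3-diene
Product: 2 cis-cyclohex-2-ene-1,4-diyl diacetate (meso)
Conditions: Pd(OAc)2 (5 mol%), LiCl (0.2 equiv), LiOAc, p-benzoquinone (2 equiv), AcOH/pentane, rt
Reagents that add atoms: acetic acid, CC(=O)O (used with lithium acetate, [Li+].CC(=O)[O-])
Why: Palladium-catalysed 1,4-diacetoxylation of a conjugated diene, in which acetoxypalladation gives a π-allyl intermediate that, with chloride occupying the metal, is opened by external acetate on the face opposite palladium, so both acetates end up cis and the product is the meso diester.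

Step 2
Reactants: 2 cis-cyclohex-2-ene-1,4-diyl diacetate; 3 dimethyl malonate
Product: 4 dimethyl 2-[(1R,4S)-4-acetoxycyclohex-2-en-1-yl]malonate
Conditions: 3, NaH, THF, 0 °C; then 2, [Pd(C3H5)Cl]2 (2.5 mol%), (1S,2S)-N,N'-cyclohexane-1,2-diylbis[2-(diphenylphosphanyl)benzamide] (7.5 mol%), THF, 0 °C
Reagents that add atoms: none
Why: Tsuji–Trost allylic alkylation run as a desymmetrisation, in which the chiral zerovalent palladium complex ionises one enantiotopic acetate with inversion and the soft malonate anion attacks the same carbon with inversion, so C9 is set with net retention and the malonate stays cis to the remaining acetate.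

Step 3
Reactants: 4 malonate acetate
Product: 5 2-[(1R,4S)-4-hydroxycyclohex-2-en-1-yl]propane-1,3-diol
Conditions: LiAlH4 (excess), THF, 0 °C to reflux; aqueous NaOH work-up
Reagents that add atoms: none
Why: Hydride reduction converts both malonate esters into hydroxymethyl groups and cleaves the acetate, while the isolated alkene and the C9 and C13 centres are not touched.

Step 4
Reactants: 5 triol
Product: 6 (1S,4R)-4-[1-hydroxy-3-(PMB-oxy)propan-2-yl]cyclohex-2-en-1-ol (C10 epimers)
Conditions: Ag2O (1.5 equiv), 4-methoxybenzyl chloride (1.1 equiv), CH2Cl2, rt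
Reagents that add atoms: 4-methoxybenzyl chloride, COc1ccc(CCl)cc1
Why: Silver-oxide-mediated Williamson monoalkylation of a 1,3-diol, in which the chelated diol reacts once and the secondary allylic hydroxyl is slower; the two hydroxymethyl arms are diastereotopic, so C10 becomes an uncontrolled centre that is erased later.

Step 5
Reactants: 6 mono-PMB ether
Product: 7 (1S,4R)-4-[1-(TBS-oxy)-3-(PMB-oxy)propan-2-yl]cyclohex-2-en-1-ol (C10 epimers)
Conditions: TBSCl (1.05 equiv), imidazole, CH2Cl2, −20 °C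
Reagents that add atoms: tert-butyldimethylsilyl chloride, CC(C)(C)[Si](C)(C)Cl
Why: Silylation is far faster at the primary than at the secondary allylic hydroxyl, which is left free for the oxidation.

Step 6
Reactants: 7 allylic alcohol
Product: 8 (4R)-4-[1-(TBS-oxy)-3-(PMB-oxy)propan-2-yl]cyclohex-2-en-1-one
Conditions: MnO2 (activated, excess), CH2Cl2, rt
Reagents that add atoms: none
Why: Chemoselective allylic alcohol oxidation under neutral conditions gives the γ-substituted enone (C13 ketone) without epimerising C9.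

Step 7
Reactants: 8 enone; 9 1-(tert-butyldimethylsilyloxy)-1-methoxyethene
Product: 11 methyl 2-{(6S)-3-oxo-6-[1-(TBS-oxy)-3-(PMB-oxy)propan-2-yl]cyclohex-1-en-1-yl}acetate, via silyl enol ether 10 (not isolated)
Conditions: 9 (1.3 equiv), LiClO4 (10 mol%), MeCN, 50 °C; evaporate; then Pd(OAc)2 (1.2 equiv), MeCN, 40 °C
Reagents that add atoms: none
Why: Mukaiyama–Michael addition of the ketene silyl acetal with silyl transfer gives the regiodefined enol ether 10, and its Saegusa–Ito dehydrogenation restores the enone with the C6–C5 acetate arm on C8, the transient C8 centre being destroyed and C9 untouched.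

Step 8
Reactants: 11 enone ester; 12 allyltrimethylsilane
Product: 13 methyl 2-{(1R,2S)-1-allyl-5-oxo-2-[1-(TBS-oxy)-3-(PMB-oxy)propan-2-yl]cyclohexyl}acetate
Conditions: 12 (2 equiv), TiCl4 (1.2 equiv), CH2Cl2, −78 °C
Reagents that add atoms: none
Why: Hosomi–Sakurai conjugate allylation, in which the TiCl4-activated β,β-disubstituted enone is attacked axially on the face opposite the C9 substituent (held pseudoaxial by allylic 1,2-strain), creating the quaternary centre C8 with the allyl group (C15–C17) trans and the acetate arm (C6) cis to the C10 chain.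

Step 9
Reactants: 13 allyl ketone
Product: 15 methyl 2-{(1R,2S)-5-oxo-1-(2-oxoethyl)-2-[1-(TBS-oxy)-3-(PMB-oxy)propan-2-yl]cyclohexyl}acetate, via diol 14 (not isolated)
Conditions: OsO4 (2 mol%), NaIO4 (4 equiv), 2,6-lutidine, dioxane/H2O 3:1, rt
Reagents that add atoms: osmium tetroxide, O=[Os](=O)(=O)=O (aldehyde oxygen, turned over by sodium periodate, [Na+].[O-]I(=O)(=O)=O)
Why: Lemieux–Johnson cleavage (dihydroxylation then periodate glycol fission, buffered by 2,6-lutidine) converts the terminal alkene into the C16 aldehyde and leaves ketone, ester, silyl ether and anisyl ether intact.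

Step 10
Reactants: 15 keto aldehyde
Product: 16 methyl 2-{5,6-dihydroxy-2-[1-(TBS-oxy)-3-(PMB-oxy)propan-2-yl]bicyclo[3.2.1]octan-1-yl}acetate (C13/C16 cis-diol)
Conditions: SmI2 (2.5 equiv), t-BuOH (2 equiv), THF, −78 to −20 °C
Reagents that add atoms: none
Why: Samarium diiodide pinacol coupling of a keto aldehyde, in which the aldehyde ketyl adds to the C13 ketone to close the five-membered ring D (the C15–C16 bridge can only span one face of ring C, which fixes C13), and chelation of both oxygens to samarium gives the cis diol at C16.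

Step 11
Reactants: 16 diol
Product: 17 methyl 2-{5-hydroxy-6-oxo-2-[1-(TBS-oxy)-3-(PMB-oxy)propan-2-yl]bicyclo[3.2.1]octan-1-yl}acetate
Conditions: IBX (1.5 equiv), DMSO, rt
Reagents that add atoms: none
Why: IBX oxidises the secondary hydroxyl of a vicinal diol to the ketone without glycol cleavage and cannot oxidise the tertiary bridgehead alcohol, giving the 13-hydroxy-16-ketone.

Step 12
Reactants: 17 ketol
Product: 18 methyl 2-{6-oxo-5-(TBS-oxy)-2-[1-(TBS-oxy)-3-(PMB-oxy)propan-2-yl]bicyclo[3.2.1]octan-1-yl}acetate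
Conditions: TBSOTf (1.5 equiv), 2,6-lutidine, CH2Cl2, −78 to 0 °C
Reagents that add atoms: tert-butyldimethylsilyl trifluoromethanesulfonate, CC(C)(C)[Si](C)(C)OS(=O)(=O)C(F)(F)F
Why: A silyl triflate with a hindered pyridine base silylates the tertiary hydroxyl at low temperature faster than it enolises the bridged ketone, and the ether blocks α-ketol rearrangement in the basic steps that follow.

Step 13
Reactants: 18 methyl ester
Product: 19 2-{6-oxo-5-(TBS-oxy)-2-[1-(TBS-oxy)-3-(PMB-oxy)propan-2-yl]bicyclo[3.2.1]octan-1-yl}acetic acid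
Conditions: LiOH·H2O, THF/MeOH/H2O, rt; then aqueous HCl to pH 3
Reagents that add atoms: lithium hydroxide, [Li+].[OH-] (carboxyl oxygen)
Why: Saponification of the unhindered methyl ester, to which the silyl ethers, the anisyl ether and the quaternary centres are stable.

Step 14
Reactants: 19 acid; 20 (R)-4-benzyl-1,3-oxazolidin-2-one
Product: 22 (R)-4-benzyl-3-(2-{6-oxo-5-(TBS-oxy)-2-[1-(TBS-oxy)-3-(PMB-oxy)propan-2-yl]bicyclo[3.2.1]octan-1-yl}acetyl)-1,3-oxazolidin-2-one, via mixed anhydride 21 (not isolated)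
Conditions: pivaloyl chloride, Et3N, THF, −20 to 0 °C; then 20, LiCl, rt
Reagents that add atoms: pivaloyl chloride, CC(C)(C)C(Cl)=O (retained only in intermediate 21)
Why: N-Acylation of the oxazolidinone through the mixed pivalic anhydride, which is attacked at the less hindered acyl group, with LiCl/Et3N activating the oxazolidinone without a strong base so that the ketone is not enolised.

Step 15
Reactants: 22 imide; 23 benzyl chloromethyl ether
Product: 24 (R)-4-benzyl-3-[(2S)-3-(benzyloxy)-2-(bicyclic core)propanoyl]-1,3-oxazolidin-2-one (C6 set)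
Conditions: TiCl4 (1.05 equiv), i-Pr2NEt (1.1 equiv), CH2Cl2, 0 °C; then 23 (2 equiv), 0 °C
Reagents that add atoms: none
Why: Auxiliary-controlled alkylation of the chelated Z titanium enolate by the oxocarbenium-like chloromethyl ether on the face away from the benzyl group of the auxiliary sets C6 (the R auxiliary gives the 6S imide, C7 = CH2OBn), the imide being enolised by TiCl4/amine in preference to the ketone.

Step 16
Reactants: 24 alkylated imide
Product: 25 S-ethyl (2S)-3-(benzyloxy)-2-(bicyclic core)propanethioate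
Conditions: EtSH, n-BuLi, THF, 0 °C; water quench
Reagents that add atoms: ethanethiol, CCS
Why: Thiolate transacylation at the exocyclic imide carbonyl under weakly basic conditions releases the auxiliary without epimerising C6 or eliminating the β-benzyloxy group, and gives a thioester that can be reduced in the presence of the ketone.

Step 17
Reactants: 25 thioester
Product: 26 (2S)-3-(benzyloxy)-2-(bicyclic core)propanal (C5 aldehyde)
Conditions: Et3SiH, Pd/C (10 mol%), acetone, rt
Reagents that add atoms: none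
Why: Fukuyama reduction, a palladium-catalysed hydrosilane reduction of the thioester that stops at the aldehyde and spares the ketone and the benzyl and anisyl ethers.

Step 18
Reactants: 26 aldehyde; 27 methyl 2-[bis(2,2,2-trifluoroethoxy)phosphoryl]propanoate
Product: 28 methyl (2Z,4S)-5-(benzyloxy)-2-methyl-4-(bicyclic core)pent-2-enoate
Conditions: 27, KN(SiMe3)2, 18-crown-6, THF, −78 °C; then 26
Reagents that add atoms: none
Why: Still–Gennari olefination, in which the potassium phosphonate anion adds to the α-branched aldehyde and fast irreversible elimination of the kinetic adduct gives the Z trisubstituted enoate (C19 cis to C6), the aldehyde reacting much faster than the hindered ketone.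

Step 19
Reactants: 28 Z-enoate
Product: 29 Z-enoate with free C1 hydroxyl (C9 chain CH(CH2OH)CH2OTBS)
Conditions: DDQ, CH2Cl2/H2O (pH 7 buffer), 0 °C
Reagents that add atoms: none
Why: Oxidative cleavage of the electron-rich 4-methoxybenzyl ether by DDQ (hydride abstraction, then hydrolysis of the hemiacetal) frees the C1 hydroxyl, while the benzyl ether, the silyl ethers and the enoate are inert.

Step 20
Reactants: 29 alcohol; 30 (triphenylphosphoranylidene)acetaldehyde
Product: 32 E-enal (C9 chain CH(CH2OTBS)CH=CH–CHO), via aldehyde 31 (not isolated)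
Conditions: DMP, CH2Cl2, 0 °C to rt; filter; then 30 (1.2 equiv), PhMe, 60 °C
Reagents that add atoms: none
Why: Periodinane oxidation to the aldehyde followed by a Wittig reaction with the formyl-stabilised ylide, which adds C2 and C3 and gives the E enal under thermodynamic control, the stabilised ylide leaving ketone and enoate alone.

Step 21
Reactants: 32 enal
Product: 33 triene (C9 bears the (1E,3Z)-1-(TIPS-oxy)-4-(TBS-oxymethyl)buta-1,3-dien-4-yl group)
Conditions: TIPSOTf (1.3 equiv), Et3N (3 equiv), CH2Cl2, −78 to −20 °C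
Reagents that add atoms: triisopropylsilyl trifluoromethanesulfonate, CC(C)[Si](OS(=O)(=O)C(F)(F)F)(C(C)C)C(C)C
Why: Soft enolisation of the enal (O-silylation, then γ-deprotonation at C10 by Et3N) gives the 1-silyloxydiene, E at the enol ether because the enal reacts in its s-trans form and with the bulky ring carbon C9 trans to C2 at the new C10=C1 bond, while the limiting silyl triflate at low temperature should leave the hindered ketone unsilylated.

Step 22
Reactants: 33 triene
Product: 34 tetracyclic Δ1 cycloadduct (3β-OTIPS, 4α-CO2Me, 4β-Me, 6β-CH2OBn, 13-OTBS, 16-oxo, 20-OTBS)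
Conditions: PhMe (5 mM), 2,6-di-tert-butyl-4-methylphenol (cat.), Et3N (cat.), 150 °C, sealed tube
Reagents that add atoms: none
Why: Thermal type 1 intramolecular Diels–Alder reaction of a 1,3,8-nonatriene, a concerted suprafacial [4+2] addition in which the HOMO of the 1-silyloxydiene (largest coefficient at C10) matches the LUMO of the Z-enoate (largest coefficient at C5), the closest known reaction type being the thermal cyclisation of tethered 1-silyloxydienes onto enoates to trans-hydrindenes. Ring A (six-membered) closes by the cycloaddition itself through the new C5–C10 and C3–C4 bonds, and ring B (five-membered) closes in the fused mode because the chain C9–C8–C6 joins the diene terminus C10 to the dienophile carbon C5. C3 is set by the E enol ether (silyloxy cis to C9) and C4 by the Z enoate (C19 cis to C6), both through suprafacial addition. C5 is set by allylic 1,3-strain at C6, whose hydrogen eclipses the C4=C5 bond so that the diene reaches the face syn to C8 and anti to the CH2OBn group, and C10 follows from the transition state in which tether and ester are exo (trans ring fusion, C20 and C19 both α). This exo mode is the selectivity the step needs, and it should be secured by the α-methyl group (which takes the endo position in preference to the ester), by the rigid bicyclo[3.2.1]octane that holds C10 axial and C6 equatorial in a gauche array, and by the inside C20 substituent, which crowds the endo arrangement.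

Step 23
Reactants: 34 cycloadduct
Product: 35 saturated tetracycle with free C7 hydroxyl
Conditions: H2 (1 atm), Pd/C, EtOAc, rt
Reagents that add atoms: none
Why: Heterogeneous hydrogenation saturates the disubstituted C1=C2 bond (no stereocentre is created) and hydrogenolyses the benzyl ether to the C7 alcohol in the same operation, while the hindered ketone and the silyl ethers survive.

Step 24
Reactants: 35 C7 alcohol
Product: 37 C7 carboxylic acid, via aldehyde 36 (not isolated)
Conditions: TEMPO (cat.), NaOCl (cat.), NaClO2, MeCN/phosphate buffer pH 6.7, 35 °C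
Reagents that add atoms: sodium chlorite, [Na+].[O-]Cl=O (carboxyl oxygen)
Why: Oxoammonium (TEMPO) oxidation of the primary alcohol to the aldehyde and chlorite oxidation in situ to the acid, under buffered conditions that tolerate silyl ethers and should not epimerise C6.

Step 25
Reactants: 37 keto acid; 38 methyltriphenylphosphonium bromide
Product: 39 16-methylene acid
Conditions: 38 (5 equiv), KOt-Bu (5 equiv), THF, rt; then 37, rt to 50 °C
Reagents that add atoms: none
Why: Wittig methylenation of the 16-ketone with excess ylide (one equivalent is consumed by the acid), a standard way to install C17 on 13-O-protected 16-oxogibberellins, with the C20 silyl ether preventing alkoxide-induced lactonisation onto C19.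

Step 26
Reactants: 39 methylene compound
Product: 40 C20 alcohol
Conditions: HF·pyridine, pyridine, THF, 0 °C to rt
Reagents that add atoms: none
Why: Buffered HF·pyridine removes the primary silyl ether much faster than the hindered secondary TIPS ether and the tertiary TBS ether, under non-basic conditions that do not trigger lactonisation of the new alcohol with the C19 ester.

Step 27
Reactants: 40 C20 alcohol
Product: 41 C20 aldehyde
Conditions: DMP, CH2Cl2, rt (directly after step 26)
Reagents that add atoms: none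
Why: Periodinane oxidation of the neopentyl primary alcohol gives the non-enolisable C20 aldehyde, the free acid and the exocyclic alkene being inert.

Step 28
Reactants: 41 aldehyde ester
Product: 42 7,19-diacid with 3-OTIPS and 13-OTBS
Conditions: KOH (2 M), MeOH/H2O, 60 °C; then aqueous HCl to pH 3
Reagents that add atoms: potassium hydroxide, [K+].[OH-] (carboxyl oxygen)
Why: Saponification of the hindered C19 methyl ester, assisted by the neighbouring aldehyde hydrate (acyl transfer through a lactol), while the 3-O-silyl group blocks the retro-aldol epimerisation at C3 that a free 3-hydroxy ester suffers in base.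

Step 29
Reactants: 42 bis-silyl ether
Product: 43 target CNP0236431.1
Conditions: Bu4NF (excess), THF, 45 °C; then aqueous HCl to pH 3
Reagents that add atoms: none
Why: Fluoride-induced desilylation (Si–F bond formation) reveals the 3β- and 13-hydroxyls, and with C19 present as a carboxylate no retro-aldol can occur and the aldehyde and the exocyclic alkene are stable to fluoride.

**Compound list**

1 | cyclohexa-1,3-diene | C1=CC=CCC1 | starting material
2 | cis-cyclohex-2-ene-1,4-diyl diacetate (meso) | CC(=O)O[C@H]1C=C[C@@H](OC(C)=O)CC1 | intermediate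
3 | dimethyl malonate | COC(=O)CC(=O)OC | starting material
4 | dimethyl 2-[(1R,4S)-4-acetoxycyclohex-2-en-1-yl]malonate | COC(=O)C(C(=O)OC)[C@H]1C=C[C@@H](OC(C)=O)CC1 | intermediate
5 | 2-[(1R,4S)-4-hydroxycyclohex-2-en-1-yl]propane-1,3-diol | OCC(CO)[C@H]1C=C[C@@H](O)CC1 | intermediate
6 | (1S,4R)-4-[1-hydroxy-3-(4-methoxybenzyloxy)propan-2-yl]cyclohex-2-en-1-ol, C10 epimers | COc1ccc(COCC(CO)[C@H]2C=C[C@@H](O)CC2)cc1 | intermediate
7 | (1S,4R)-4-[1-(tert-butyldimethylsilyloxy)-3-(4-methoxybenzyloxy)propan-2-yl]cyclohex-2-en-1-ol, C10 epimers | COc1ccc(COCC(CO[Si](C)(C)C(C)(C)C)[C@H]2C=C[C@@H](O)CC2)cc1 | intermediate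
8 | (4R)-4-[1-(tert-butyldimethylsilyloxy)-3-(4-methoxybenzyloxy)propan-2-yl]cyclohex-2-en-1-one | COc1ccc(COCC(CO[Si](C)(C)C(C)(C)C)[C@H]2C=CC(=O)CC2)cc1 | intermediate
9 | 1-(tert-butyldimethylsilyloxy)-1-methoxyethene | C=C(OC)O[Si](C)(C)C(C)(C)C | starting material
10 | methyl 2-{3-(TBS-oxy)-6-[1-(TBS-oxy)-3-(PMB-oxy)propan-2-yl]cyclohex-2-en-1-yl}acetate (ring substituents trans) | COC(=O)C[C@@H]1C=C(O[Si](C)(C)C(C)(C)C)CC[C@H]1C(CO[Si](C)(C)C(C)(C)C)COCc1ccc(OC)cc1 | intermediate (not isolated)
11 | methyl 2-{(6S)-3-oxo-6-[1-(TBS-oxy)-3-(PMB-oxy)propan-2-yl]cyclohex-1-en-1-yl}acetate | COC(=O)CC1=CC(=O)CC[C@H]1C(CO[Si](C)(C)C(C)(C)C)COCc1ccc(OC)cc1 | intermediate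
12 | allyltrimethylsilane | C=CC[Si](C)(C)C | starting material
13 | methyl 2-{(1R,2S)-1-allyl-5-oxo-2-[1-(TBS-oxy)-3-(PMB-oxy)propan-2-yl]cyclohexyl}acetate | COC(=O)C[C@@]1(CC=C)CC(=O)CC[C@H]1C(CO[Si](C)(C)C(C)(C)C)COCc1ccc(OC)cc1 | intermediate
14 | methyl 2-{(1R,2S)-1-(2,3-dihydroxypropyl)-5-oxo-2-[1-(TBS-oxy)-3-(PMB-oxy)propan-2-yl]cyclohexyl}acetate | COC(=O)C[C@@]1(CC(O)CO)CC(=O)CC[C@H]1C(CO[Si](C)(C)C(C)(C)C)COCc1ccc(OC)cc1 | intermediate (not isolated)
15 | methyl 2-{(1R,2S)-5-oxo-1-(2-oxoethyl)-2-[1-(TBS-oxy)-3-(PMB-oxy)propan-2-yl]cyclohexyl}acetate | COC(=O)C[C@@]1(CC=O)CC(=O)CC[C@H]1C(CO[Si](C)(C)C(C)(C)C)COCc1ccc(OC)cc1 | intermediate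
16 | methyl 2-{5,6-dihydroxy-2-[1-(TBS-oxy)-3-(PMB-oxy)propan-2-yl]bicyclo[3.2.1]octan-1-yl}acetate (bicyclo locants 1, 2, 5, 6 = C8, C9, C13, C16; cis-diol; C8, C9, C13 as in the target) | O[C@@H]1C[C@]2(CC(=O)OC)C[C@@]1(O)CC[C@H]2C(CO[Si](C)(C)C(C)(C)C)COCc1ccc(OC)cc1 | intermediate
17 | methyl 2-{5-hydroxy-6-oxo-2-[1-(TBS-oxy)-3-(PMB-oxy)propan-2-yl]bicyclo[3.2.1]octan-1-yl}acetate | O=C1C[C@]2(CC(=O)OC)C[C@@]1(O)CC[C@H]2C(CO[Si](C)(C)C(C)(C)C)COCc1ccc(OC)cc1 | intermediate
18 | methyl 2-{6-oxo-5-(TBS-oxy)-2-[1-(TBS-oxy)-3-(PMB-oxy)propan-2-yl]bicyclo[3.2.1]octan-1-yl}acetate | O=C1C[C@]2(CC(=O)OC)C[C@@]1(O[Si](C)(C)C(C)(C)C)CC[C@H]2C(CO[Si](C)(C)C(C)(C)C)COCc1ccc(OC)cc1 | intermediate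
19 | 2-{6-oxo-5-(TBS-oxy)-2-[1-(TBS-oxy)-3-(PMB-oxy)propan-2-yl]bicyclo[3.2.1]octan-1-yl}acetic acid | O=C1C[C@]2(CC(=O)O)C[C@@]1(O[Si](C)(C)C(C)(C)C)CC[C@H]2C(CO[Si](C)(C)C(C)(C)C)COCc1ccc(OC)cc1 | intermediate
20 | (R)-4-benzyl-1,3-oxazolidin-2-one | O=C1N[C@H](Cc2ccccc2)CO1 | starting material
21 | mixed anhydride of acid 19 with pivalic acid | O=C1C[C@]2(CC(=O)OC(=O)C(C)(C)C)C[C@@]1(O[Si](C)(C)C(C)(C)C)CC[C@H]2C(CO[Si](C)(C)C(C)(C)C)COCc1ccc(OC)cc1 | intermediate (not isolated)
22 | (R)-4-benzyl-3-acyl-1,3-oxazolidin-2-one of acid 19 | O=C1C[C@]2(CC(=O)N3[C@H](Cc4ccccc4)COC3=O)C[C@@]1(O[Si](C)(C)C(C)(C)C)CC[C@H]2C(CO[Si](C)(C)C(C)(C)C)COCc1ccc(OC)cc1 | intermediate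
23 | benzyl chloromethyl ether | ClCOCc1ccccc1 | starting material
24 | imide 22 carrying CH2OBn at C6, (2S)-3-(benzyloxy)propanoyl imide | O=C1C[C@]2([C@@H](COCc3ccccc3)C(=O)N3[C@H](Cc4ccccc4)COC3=O)C[C@@]1(O[Si](C)(C)C(C)(C)C)CC[C@H]2C(CO[Si](C)(C)C(C)(C)C)COCc1ccc(OC)cc1 | intermediate
25 | S-ethyl (2S)-3-(benzyloxy)-2-(bicyclic core)propanethioate | O=C1C[C@]2([C@@H](COCc3ccccc3)C(=O)SCC)C[C@@]1(O[Si](C)(C)C(C)(C)C)CC[C@H]2C(CO[Si](C)(C)C(C)(C)C)COCc1ccc(OC)cc1 | intermediate
26 | (2S)-3-(benzyloxy)-2-(bicyclic core)propanal | O=C1C[C@]2([C@@H](COCc3ccccc3)C=O)C[C@@]1(O[Si](C)(C)C(C)(C)C)CC[C@H]2C(CO[Si](C)(C)C(C)(C)C)COCc1ccc(OC)cc1 | intermediate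
27 | methyl 2-[bis(2,2,2-trifluoroethoxy)phosphoryl]propanoate | COC(=O)C(C)P(=O)(OCC(F)(F)F)OCC(F)(F)F | starting material
28 | methyl (2Z,4S)-5-(benzyloxy)-2-methyl-4-(bicyclic core)pent-2-enoate, C9 chain CH(CH2OTBS)CH2OPMB | O=C1C[C@]2([C@@H](COCc3ccccc3)/C=C(/C)C(=O)OC)C[C@@]1(O[Si](C)(C)C(C)(C)C)CC[C@H]2C(CO[Si](C)(C)C(C)(C)C)COCc1ccc(OC)cc1 | intermediate
29 | Z-enoate 28 with the PMB ether replaced by a free C1 hydroxyl | O=C1C[C@]2([C@@H](COCc3ccccc3)/C=C(/C)C(=O)OC)C[C@@]1(O[Si](C)(C)C(C)(C)C)CC[C@H]2C(CO)CO[Si](C)(C)C(C)(C)C | intermediate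
30 | (triphenylphosphoranylidene)acetaldehyde | O=CC=P(c1ccccc1)(c1ccccc1)c1ccccc1 | starting material
31 | C1 aldehyde, C9 chain CH(CHO)CH2OTBS | O=C1C[C@]2([C@@H](COCc3ccccc3)/C=C(/C)C(=O)OC)C[C@@]1(O[Si](C)(C)C(C)(C)C)CC[C@H]2C(C=O)CO[Si](C)(C)C(C)(C)C | intermediate (not isolated)
32 | E-enal, C9 chain CH(CH2OTBS)CH=CH–CHO | O=C1C[C@]2([C@@H](COCc3ccccc3)/C=C(/C)C(=O)OC)C[C@@]1(O[Si](C)(C)C(C)(C)C)CC[C@H]2C(CO[Si](C)(C)C(C)(C)C)/C=C/C=O | intermediate
33 | triene: 16-oxo-13-OTBS bicyclo[3.2.1]octane with the Z-enoate chain on C8 and the (1E,3Z)-1-(TIPS-oxy)-4-(TBS-oxymethyl)buta-1,3-dien-4-yl group on C9 | O=C1C[C@]2([C@@H](COCc3ccccc3)/C=C(/C)C(=O)OC)C[C@@]1(O[Si](C)(C)C(C)(C)C)CC[C@H]2/C(CO[Si](C)(C)C(C)(C)C)=C/C=C/O[Si](C(C)C)(C(C)C)C(C)C | intermediate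
34 | tetracyclic Δ1 cycloadduct: 3β-OTIPS, 4α-CO2Me (C19), 4β-Me, 5β-H, 6β-CH2OBn, 9β-H, 10α-CH2OTBS, 13-OTBS, 16-oxo-17-nor | O=C1C[C@]23C[C@@]1(O[Si](C)(C)C(C)(C)C)CC[C@H]2[C@]1(CO[Si](C)(C)C(C)(C)C)C=C[C@H](O[Si](C(C)C)(C(C)C)C(C)C)[C@@](C)(C(=O)OC)[C@H]1[C@@H]3COCc1ccccc1 | intermediate
35 | 1,2-dihydro compound with 7-hydroxyl | O=C1C[C@]23C[C@@]1(O[Si](C)(C)C(C)(C)C)CC[C@H]2[C@]1(CO[Si](C)(C)C(C)(C)C)CC[C@H](O[Si](C(C)C)(C(C)C)C(C)C)[C@@](C)(C(=O)OC)[C@H]1[C@@H]3CO | intermediate
36 | 7-aldehyde | O=C1C[C@]23C[C@@]1(O[Si](C)(C)C(C)(C)C)CC[C@H]2[C@]1(CO[Si](C)(C)C(C)(C)C)CC[C@H](O[Si](C(C)C)(C(C)C)C(C)C)[C@@](C)(C(=O)OC)[C@H]1[C@@H]3C=O | intermediate (not isolated)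
37 | 7-oic acid, 16-ketone | O=C1C[C@]23C[C@@]1(O[Si](C)(C)C(C)(C)C)CC[C@H]2[C@]1(CO[Si](C)(C)C(C)(C)C)CC[C@H](O[Si](C(C)C)(C(C)C)C(C)C)[C@@](C)(C(=O)OC)[C@H]1[C@@H]3C(=O)O | intermediate
38 | methyltriphenylphosphonium bromide | C[P+](c1ccccc1)(c1ccccc1)c1ccccc1.[Br-] | starting material
39 | 16-methylene 7-oic acid, 19-methyl ester, 20-OTBS | C=C1C[C@]23C[C@@]1(O[Si](C)(C)C(C)(C)C)CC[C@H]2[C@]1(CO[Si](C)(C)C(C)(C)C)CC[C@H](O[Si](C(C)C)(C(C)C)C(C)C)[C@@](C)(C(=O)OC)[C@H]1[C@@H]3C(=O)O | intermediate
40 | 20-alcohol | C=C1C[C@]23C[C@@]1(O[Si](C)(C)C(C)(C)C)CC[C@H]2[C@]1(CO)CC[C@H](O[Si](C(C)C)(C(C)C)C(C)C)[C@@](C)(C(=O)OC)[C@H]1[C@@H]3C(=O)O | intermediate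
41 | 20-aldehyde, 19-methyl ester | C=C1C[C@]23C[C@@]1(O[Si](C)(C)C(C)(C)C)CC[C@H]2[C@]1(C=O)CC[C@H](O[Si](C(C)C)(C(C)C)C(C)C)[C@@](C)(C(=O)OC)[C@H]1[C@@H]3C(=O)O | intermediate
42 | 7,19-diacid 20-aldehyde, 3-OTIPS, 13-OTBS | C=C1C[C@]23C[C@@]1(O[Si](C)(C)C(C)(C)C)CC[C@H]2[C@]1(C=O)CC[C@H](O[Si](C(C)C)(C(C)C)C(C)C)[C@@](C)(C(=O)O)[C@H]1[C@@H]3C(=O)O | intermediate
43 | CNP0236431.1 (3β,13-dihydroxy-20-oxo-gibberell-16-ene-7,19-dioic acid) | C=C1C[C@]23C[C@@]1(O)CC[C@H]2[C@]1(C=O)CC[C@H](O)[C@@](C)(C(=O)O)[C@H]1[C@@H]3C(=O)O | target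

**Count and risks**

Total step count: 29. Longest linear sequence: 29 steps (1 to 43); the partners 3, 9, 12, 20, 23, 27, 30 and 38 are purchased.

Steps most likely to fail:

1. Step 22 (cycloaddition). The ring closure may be too slow at a temperature the silyl dienol ether tolerates, so that [1,5]-hydrogen migration from C20 or loss of the diene competes, and part of the material may react through the ester-endo (cis-fused) mode. Fallback with a more electrophilic dienophile: setting out from enoate 28, the methyl ester would be cleaved with Me3SnOH to the Z-enoic acid F1 and re-esterified with 2,2,2-trifluoroethanol (EDC, DMAP) to the trifluoroethyl Z-enoate F2. The operations of steps 19, 20 and 21 would then give the primary alcohol F3, the aldehyde F4 (not isolated), the E-enal F5 and the silyloxy triene F6. Heating F6 should give the trifluoroethyl cycloadduct F7 at a lower temperature, and NaOMe in MeOH would exchange the activated ester for the methyl ester, rejoining the route at 34.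

2. Step 15 (auxiliary alkylation). The neopentyl-type titanium enolate may alkylate sluggishly, leaving time for enolisation of the 16-ketone or attack of TiCl4 on the silyl ethers. Fallback by aldol-type C–C bond formation instead of alkylation: from imide 22 the same enolate would be hydroxymethylated with 1,3,5-trioxane/TiCl4 to the β-hydroxy imide F8, which would be O-benzylated under acid catalysis (benzyl 2,2,2-trichloroacetimidate, TfOH) to rejoin the route at 24.

3. Step 10 (pinacol closure of ring D). Over-reduction of the aldehyde or acylation of the samarium alkoxide by the C5 ester may outrun the carbonyl coupling. Fallback by umpolung instead of reduction: from keto aldehyde 15, an N-heterocyclic carbene (triazolium salt, DBU, THF) would turn the aldehyde into an acyl anion equivalent that adds to the C13 ketone (intramolecular crossed benzoin reaction) and gives ketol 17 directly, bypassing diol 16; no compound outside the list is made (none, F0).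

Further compounds
F1 | step 22 | Z-enoic acid from 28 (C19 CO2H) | O=C1C[C@]2([C@@H](COCc3ccccc3)/C=C(/C)C(=O)O)C[C@@]1(O[Si](C)(C)C(C)(C)C)CC[C@H]2C(CO[Si](C)(C)C(C)(C)C)COCc1ccc(OC)cc1
F2 | step 22 | 2,2,2-trifluoroethyl Z-enoate | O=C1C[C@]2([C@@H](COCc3ccccc3)/C=C(/C)C(=O)OCC(F)(F)F)C[C@@]1(O[Si](C)(C)C(C)(C)C)CC[C@H]2C(CO[Si](C)(C)C(C)(C)C)COCc1ccc(OC)cc1
F3 | step 22 | trifluoroethyl Z-enoate with free C1 hydroxyl | O=C1C[C@]2([C@@H](COCc3ccccc3)/C=C(/C)C(=O)OCC(F)(F)F)C[C@@]1(O[Si](C)(C)C(C)(C)C)CC[C@H]2C(CO)CO[Si](C)(C)C(C)(C)C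
F4 | step 22 | C1 aldehyde of the trifluoroethyl series (not isolated) | O=C1C[C@]2([C@@H](COCc3ccccc3)/C=C(/C)C(=O)OCC(F)(F)F)C[C@@]1(O[Si](C)(C)C(C)(C)C)CC[C@H]2C(C=O)CO[Si](C)(C)C(C)(C)C
F5 | step 22 | E-enal of the trifluoroethyl series | O=C1C[C@]2([C@@H](COCc3ccccc3)/C=C(/C)C(=O)OCC(F)(F)F)C[C@@]1(O[Si](C)(C)C(C)(C)C)CC[C@H]2C(CO[Si](C)(C)C(C)(C)C)/C=C/C=O
F6 | step 22 | silyloxy triene of the trifluoroethyl series | O=C1C[C@]2([C@@H](COCc3ccccc3)/C=C(/C)C(=O)OCC(F)(F)F)C[C@@]1(O[Si](C)(C)C(C)(C)C)CC[C@H]2/C(CO[Si](C)(C)C(C)(C)C)=C/C=C/O[Si](C(C)C)(C(C)C)C(C)C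
F7 | step 22 | trifluoroethyl cycloadduct (19-trifluoroethyl ester analogue of 34) | O=C1C[C@]23C[C@@]1(O[Si](C)(C)C(C)(C)C)CC[C@H]2[C@]1(CO[Si](C)(C)C(C)(C)C)C=C[C@H](O[Si](C(C)C)(C(C)C)C(C)C)[C@@](C)(C(=O)OCC(F)(F)F)[C@H]1[C@@H]3COCc1ccccc1
F8 | step 15 | β-hydroxy imide (C6 bearing CH2OH) | O=C1C[C@]2([C@@H](CO)C(=O)N3[C@H](Cc4ccccc4)COC3=O)C[C@@]1(O[Si](C)(C)C(C)(C)C)CC[C@H]2C(CO[Si](C)(C)C(C)(C)C)COCc1ccc(OC)cc1
F0 | step 10 | none | none
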